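I begin with the crystals. The birch run is this very flask followed so far, and its target figure includes the crystals.

| setting | birch | flask |
|---|---|---|
| substrate | 1.7 M | 1.7 M |
| partner | 1.7 M | 1.70 M |
| remark | the very flask that is asked about, followed so far |  |
| time |  | 8.0 h |

birch run (percent of the substrate charged)

| time / h | target / % | crystals / % |
|---|---|---|
| 0.833 | 51.1 | 0.1 |
| 1.50 | 59.0 | 0.9 |
| 2.50 | 61.4 | 4.0 |
| 3.00 | 61.1 | 4.2 |

(readings scatter by 0.3 percentage points)

- what is said of target includes crystals
- crystals is a solid; its amount is given per volume of the solution

1. how much target and crystals together there is at 8.0 h, in percent of the substrate charged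
2. concentration of target in solution at 8.0 h, in percent of saturation

I subtract the solid at 3.00 h to get what is dissolved, as a fraction of the substrate charged:

dissolved share = 61.1 % − 4.2 % = 56.9 %

The crystals reading rose by 0.2 percentage points over the last interval, less than the scatter of 0.3 points, so I read this share as saturation. Multiplied by the substrate charge, it gives my reading of the solubility, the quantity I carry forward:

solubility = 56.9 % × 1.7 M = 0.967 M

Now I turn the question round. For this flask to stand below saturation at 8.0 h, its total would have to fall under that share, a drop of 4.2 points, or 14.0 times the scatter. The last two totals differ by 0.3 points, so I keep the total near 61.1 % and expect a full solution over the crystals.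

The forecast, a little higher on the total, gives 61.4 % and 100 % of saturation: “Solution should be essentially saturated”.

The flask gives 61.7 % and 100 % of saturation, with crystals at 4.62 %.

    crystals ⇌ target, rate k1*(cs1 - [target]) while solid is left; crystals form when [target] > cs1 (solubility = 0.970 M, k = 0.0220 /s)
    substrate + partner → isomer of the product (k = 4.10 × 10⁻⁴ /M/s)
    partner + tautomer → target (k = 0.640 /M/s)
    substrate ⇌ tautomer (K = 0.580, k = 4.80 × 10⁻⁴ /s)

This flask's total at 8.0 h less my share leaves 4.8 points for the solid by my reckoning. The same reckoning goes to the neighbour charged with 1.0 M of substrate, partner held. There my reading of the solubility comes to 96.7 % of the substrate charge, and the neighbour's total of 50.1 % lies below it, at 51.8 % of saturation by my reckoning. At 8.00 h that neighbour holds crystals at 0 %.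

The readings were computed with constants of no real substance.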